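The earlier runs and the new flask are simulated from invented constants, and the scatter is random.

Watch what goes missing.

in all of them: starting complex 0.057 M; incoming ligand 0.0855 M

| flask | capture agent | remark | time |
|---|---|---|---|
| elm | 8 mM | run made earlier |  |
| alder | 13 mM | run made earlier |  |
| flask | 5.70 mM |  | 12 h |

| run | time / h | complex with one exchanged / % | complex with two exchanged / % | starting complex / % |
|---|---|---|---|---|
| elm | 0.417 | 64 | 15 | 17 |
| elm | 1.33 | 79 | 11 | 2 |
| elm | 4.00 | 68 | 11 | 0 |
| elm | 15.0 | 53 | 6 | 1 |
| alder | 0.417 | 64 | 16 | 20 |
| alder | 1.33 | 72 | 10 | 5 |
| alder | 4.00 | 61 | 9 | 0 |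
| alder | 15.0 | 48 | 5 | 2 |

(readings scatter by 1.5 percentage points)

* time, not beyond 12 h, at which the flask holds most complex with one exchanged
* the amount of complex with one exchanged, in percent of the starting complex charged, at that time
* earliest time at which at least nineteen twentieths of that best amount are there
* latest time at which they still are



1. I added the three read complexes at 1.33 h and subtracted from the whole charge. I called the gap, expressed per capture agent charged, the toll: missing share × c(starting complex) / c(capture agent). The elm run gives 57.0% and the alder run 57.0%, so I carried 57.0%.

2. This seems to clash with the last elm reading. At 15.0 h, 40.0% of the charge was missing, more than the 14.0% of it that the capture agent amounts to.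

3. I took one capture agent to remove one complex. Then about 26 percentage points of the elm loss at 15.0 h, as read, went another way, a second drain beside capture. So I used the toll as a ratio for the early hours of these runs, not as a stoichiometry.

4. For the new flask, the toll asks 5.70% of the charge. Taking the other two complexes from the elm reading at 1.33 h, I expected about 81.3% of complex with one exchanged in the new flask at that time.

5. The forecast gave 81% at 1.3 h, with the window from 0.7 h to 2.9 h, and held that “the agent acts as if catalytic”.

6. The flask peaked at 77.7% at 1.51 h, and the window asked for ran from 0.779 h to 3.29 h. At the peak it also held 12.0% of complex with two exchanged. Against the toll's 5.70%, side product and trapped intermediate together stood at 6.70% at 1.20 h.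

    leaving ligand + complex with two exchanged → side product (k = 0.0680 M⁻¹ min⁻¹)
    complex with one exchanged + capture agent → trapped intermediate (k = 0.140 M⁻¹ min⁻¹)
    starting complex + incoming ligand → leaving ligand + complex with one exchanged (k = 1.50 M⁻¹ min⁻¹)
    complex with one exchanged + incoming ligand ⇌ leaving ligand + complex with two exchanged (K = 0.490, k = 0.770 M⁻¹ min⁻¹)

7. The neighbour flask with 0.034 M of incoming ligand has 0.596 equiv of it to the starting complex; that ligand is the limiting reagent, with 0% left at 12.0 h. One exchange per ligand pays for 59.6% of the charge; less the toll's share, I expected 53.9%. The computed best is 53.2%.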